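(The earlier runs and the new flask were computed for substances that don't exist, and the scatter is random.)

The ratio of the G left at 8.00 h to the G left at 20.0 h is 2.23 in Saturday's run and 2.14 in Tuesday's. Dividing that span of hours by the logarithm of the ratio gives what I call the fall time: the hours in which the logarithm of the G fraction drops by one.

| flask | G | L | remark | time |
|---|---|---|---|---|
| Saturday's | 0.95 M | 200 mM (held) | run made earlier |  |
| Tuesday's | 1.4 M | 200 mM (held) | run made earlier |  |
| flask | 1.9 M | 200 mM (held) |  | 25 h |

- Saturday's (time / h: E / %, G / %): 1.33: 3.5, 95.8; 4.00: 17.7, 82.3; 8.00: 37.4, 61.7; 10.0: 44.2, 54.7; 15.0: 60.8, 39.1; 20.0: 72.9, 27.7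
- Tuesday's (time / h: E / %, G / %): 1.50: 5.8, 93.7; 2.50: 10.0, 90.2; 4.00: 18.2, 83.9; 8.00: 34.1, 66.5; 12.0: 48.3, 51.4; 20.0: 68.4, 31.1

(readings scatter by 1 percentage point)

1. the E in the flask at 25 h, as a percentage of the G charged
2. the G in the flask at 25 h, as a percentage of the G charged

- the numbers in the tables scatter by 1 percentage point (one standard deviation)
- at the start none of L is in solution

E and G add up to the charge within the scatter, so I read E as what G has lost. I take G to fall with one constant after a delay, pseudo-first-order:

G fraction = exp(−(t − delay) / fall time)

The readings give these fall times: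

Saturday's: 15.0 h; Tuesday's: 15.8 h

Tuesday's fall time, at the larger charge, is longer than Saturday's by 0.800 h. The flask's charge lies beyond Tuesday's by 1.11 of the step from Saturday's charge to Tuesday's.

Carried along a straight line in the charge to 1.9 M, the flask's fall time 16.7 h is my estimate.

Averaged over both runs, the delay read back from the last readings is 1.16 h.

So I draw the flask's curve this way. It starts flat, with none of L in solution, and has its knee at that delay. E then starts up with a slope of 0.0599 h⁻¹ in fractions of the charge. E crosses G near 12.7 h. At 25 h I reckon G at 24.0% and E at 76.0%. The formula's level is the whole charge as E.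

The forecast says E 74% and G 26%, adding “This is an extrapolation, so the range is fairly wide”; my G lies 2 percentage points below its figure.

The flask gives E 75.5% and G 24.5%.

    Z → Q (k = 0.0534 h⁻¹)
    G + Z → E (k = 0.423 L mol⁻¹ h⁻¹)
    L ⇌ Z, rate k3*(csat - [Z]) (kL = 1.06 h⁻¹)

With my delay, that result means a fall time of 16.9 h in this flask, against my 16.7 h. Z is dissolved L and Q the other product; in the flask Z stands at 0.113 M at 2.50 h and 0.161 M at 25.0 h, and one over the constant of G + Z → E times the Z at 12.5 h is 17.4 h. For the neighbour charged with 0.47 M of G, the same line, run back from 16.7 h, gives a fall time of 14.1 h and G 18.4% at 25 h; that neighbour holds G 16.6%.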